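## Retrosynthetic overview

1. Target ⇒ syn-dihydroxylation (C9–O, C10–O) of a Δ9 vinyl-epoxide ester ⇒ O6-acylation ⇒ spiro-epoxide from C6-hydroxyl-directed epoxidation of an 8(14),9-diene-4,6-diol. This epoxidation sets quaternary C8 and fixes the order of the late steps (O6 stays free until the oxirane is in).
2. Diene diol ⇒ seven-membered ring closed at C9=C10 by ethylene ene–yne cross-metathesis/ring-closing metathesis of a monocyclic homopropargylic diol carrying a (Z)-propenyl group on C1.
3. Homopropargylic diol ⇒ chelate-controlled propargylation of a C6 aldehyde ⇒ isopropyl addition to the C4 ketone of a 2-(dimethoxymethyl)cyclopentanone.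
4. That ketone ⇒ 3-methylcyclopent-2-enone + (Z)-propenyl alane + trimethyl orthoformate in one enantioselective conjugate addition/enolate acetalisation (C1 and C5).
5. Ring order: cyclopentane (present in the starting enone) → cycloheptadiene (metathesis) → oxirane (directed epoxidation).

Assumption: the SMILES is taken as drawn, i.e. (1S,4R,5S,6S,8S,9S,10S) in daucane numbering (C1 = methyl-bearing ring-fusion carbon, C4 = isopropyl carbinol, C5 = ring-fusion CH, C6–C10 = seven-membered ring, C14 = carbon on C8 outside the ring); α is the face of H-5.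

## Route

Step 1
Reactants: 1 3-methylcyclopent-2-en-1-one; 2 (Z)-1-bromoprop-1-ene
Product: 6 (2S,3R)-2-(dimethoxymethyl)-3-methyl-3-[(Z)-prop-1-en-1-yl]cyclopentan-1-one, via (Z)-prop-1-enyllithium 3 (not isolated), via (Z)-propenyl diisobutylalane 4 (not isolated), via aluminium enolate 5 (not isolated)
Conditions: 2, t-BuLi (2 equiv), Et2O, −78 °C; i-Bu2AlCl, −78 to 0 °C; then 1, Cu(OTf)2 (5 mol%), chiral sulfonate-imidazolinium carbene precursor L* (6 mol%), THF, −30 °C; then HC(OMe)3 (3 equiv), TMSOTf (10 mol%), −78 to −40 °C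
Reagents that add atoms: trimethyl orthoformate, COC(OC)OC
Why: Proposed new method: the copper–carbene catalyst formed from Cu(OTf)2 and L* transfers the (Z)-propenyl group of alane 4 to the β-carbon of 1 and sets C1 (closest known reaction: copper-catalysed enantioselective conjugate addition of alkenyl and silylvinyl alanes to β-methyl cycloalkenones, not shown for a Z-alkenyl alane or with C-acetalisation in the same flask); the regiodefined enolate 5 then attacks the dimethoxycarbenium ion (Mukaiyama-type) anti to the Z-propenyl group, whose cis-methyl is pushed over that face by allylic 1,3-strain, so C5 forms with the acetal carbon cis to the ring methyl, which is also the expected thermodynamic epimer.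

Step 2
Reactants: 6 (2S,3R)-2-(dimethoxymethyl)-3-methyl-3-[(Z)-prop-1-en-1-yl]cyclopentan-1-one
Product: 7 (1R,2R,3R)-2-(dimethoxymethyl)-3-methyl-1-(propan-2-yl)-3-[(Z)-prop-1-en-1-yl]cyclopentan-1-ol
Conditions: i-PrMgCl (2 equiv), CeCl3 (2.2 equiv, anhydrous), THF, −78 to −20 °C
Reagents that add atoms: isopropylmagnesium chloride, CC(C)[Mg]Cl
Why: Organocerium (Imamoto) 1,2-addition suppresses enolisation and reduction, and isopropyl enters anti to the neighbouring dimethoxymethyl group, giving the C4 carbinol with OH cis to C6 (4β-OH).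

Step 3
Reactants: 7 (1R,2R,3R)-2-(dimethoxymethyl)-3-methyl-1-(propan-2-yl)-3-[(Z)-prop-1-en-1-yl]cyclopentan-1-ol
Product: 9 (1R,2S,3R)-2-[(1S)-1-hydroxybut-3-yn-1-yl]-3-methyl-1-(propan-2-yl)-3-[(Z)-prop-1-en-1-yl]cyclopentan-1-ol, via hydroxy aldehyde 8 (not isolated)
Conditions: Amberlyst-15, THF–H2O (4:1), 0 °C to rt; filter; then Zn dust (3 equiv), HC≡CCH2Br (2 equiv), sat. aq. NH4Cl, 0 °C to rt
Reagents that add atoms: water, O; 3-bromoprop-1-yne, C#CCBr
Why: Mild acetal hydrolysis followed by aqueous zinc Barbier propargylation through the allenylzinc (SE2'); Cram-chelate control (zinc bridging the tertiary C4 oxygen and the aldehyde oxygen, attack on the exposed face of the chelate) gives the 1,3-anti diol, i.e. (6S).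

Step 4
Reactants: 9 (1R,2S,3R)-2-[(1S)-1-hydroxybut-3-yn-1-yl]-3-methyl-1-(propan-2-yl)-3-[(Z)-prop-1-en-1-yl]cyclopentan-1-ol
Product: 11 (1R,4R,5S,6S)-dauca-8(14),9-diene-4,6-diol, via triene diol 10 (not isolated)
Conditions: H2C=CH2 (1 atm), second-generation Grubbs catalyst (5 mol%), toluene, 60 °C; then argon sparge, 80 °C
Reagents that add atoms: ethylene, C=C
Why: Ene–yne cross-metathesis of the terminal alkyne with ethylene builds the 2-substituted butadiene 10, and diene–ene ring-closing metathesis onto the (Z)-propenyl group (loss of propene) closes the seven-membered ring at C9=C10; no stereocentre is formed.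

Step 5
Reactants: 11 (1R,4R,5S,6S)-dauca-8(14),9-diene-4,6-diol
Product: 12 (1R,4R,5S,6S,8R)-8,14-epoxydauc-9-ene-4,6-diol
Conditions: VO(acac)2 (5 mol%), t-BuOOH (1.3 equiv, decane solution), CH2Cl2, 0 °C to rt
Reagents that add atoms: tert-butyl hydroperoxide, CC(C)(C)OO
Why: Vanadium-catalysed hydroxyl-directed epoxidation: the vanadate ester of the homoallylic C6–OH delivers oxygen to the exocyclic alkene on its own (α) face and sets C8, while the ring alkene is out of reach and the tertiary C4–OH lies on the other face.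

Step 6
Reactants: 12 (1R,4R,5S,6S,8R)-8,14-epoxydauc-9-ene-4,6-diol
Product: 13 (1R,4R,5S,6S,8R)-8,14-epoxy-4-hydroxydauc-9-en-6-yl 3-methylbutanoate
Conditions: (i-BuCO)2O (1.5 equiv), DMAP (10 mol%), Et3N, CH2Cl2, 0 °C to rt
Reagents that add atoms: 3-methylbutanoic anhydride, CC(C)CC(=O)OC(=O)CC(C)C
Why: DMAP-catalysed acyl transfer esterifies the only secondary hydroxyl; the tertiary C4–OH and the vinyl epoxide are inert to these basic conditions.

Step 7
Reactants: 13 (1R,4R,5S,6S,8R)-8,14-epoxy-4-hydroxydauc-9-en-6-yl 3-methylbutanoate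
Product: 14 (1S,4R,5S,6S,8S,9S,10S)-8,14-epoxy-4,9,10-trihydroxydaucan-6-yl 3-methylbutanoate
Conditions: OsO4 (2 mol%), NMO (1.5 equiv), acetone–H2O (4:1), 0 °C to rt
Reagents that add atoms: N-methylmorpholine N-oxide, C[N+]1([O-])CCOCC1; water, O
Why: Upjohn catalytic syn-dihydroxylation of the only remaining alkene; osmium tetroxide should approach anti to the axial angular methyl on C1 and anti to the epoxide methylene on C8, giving the 9α,10α-diol.

## Compound list

1 | 3-methylcyclopent-2-en-1-one | CC1=CC(=O)CC1 | starting material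
2 | (Z)-1-bromoprop-1-ene | C/C=C\Br | starting material
3 | (Z)-prop-1-enyllithium | [Li]/C=C\C | intermediate
4 | diisobutyl[(Z)-prop-1-en-1-yl]aluminium | C/C=C\[Al](CC(C)C)CC(C)C | intermediate
5 | diisobutylaluminium (R)-3-methyl-3-[(Z)-prop-1-en-1-yl]cyclopent-1-en-1-olate | C[C@]1(/C=C\C)CCC(O[Al](CC(C)C)CC(C)C)=C1 | intermediate
6 | (2S,3R)-2-(dimethoxymethyl)-3-methyl-3-[(Z)-prop-1-en-1-yl]cyclopentan-1-one | COC(OC)[C@@H]1[C@@](C)(/C=C\C)CCC1=O | intermediate
7 | (1R,2R,3R)-2-(dimethoxymethyl)-3-methyl-1-(propan-2-yl)-3-[(Z)-prop-1-en-1-yl]cyclopentan-1-ol | COC(OC)[C@@H]1[C@@](C)(/C=C\C)CC[C@@]1(O)C(C)C | intermediate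
8 | (1R,2R,5R)-2-hydroxy-5-methyl-2-(propan-2-yl)-5-[(Z)-prop-1-en-1-yl]cyclopentane-1-carbaldehyde | O=C[C@@H]1[C@@](C)(/C=C\C)CC[C@@]1(O)C(C)C | intermediate
9 | (1R,2S,3R)-2-[(1S)-1-hydroxybut-3-yn-1-yl]-3-methyl-1-(propan-2-yl)-3-[(Z)-prop-1-en-1-yl]cyclopentan-1-ol | C#CC[C@H](O)[C@@H]1[C@@](C)(/C=C\C)CC[C@@]1(O)C(C)C | intermediate
10 | (1R,2S,3R)-2-[(1S)-1-hydroxy-3-methylidenepent-4-en-1-yl]-3-methyl-1-(propan-2-yl)-3-[(Z)-prop-1-en-1-yl]cyclopentan-1-ol | C=CC(=C)C[C@H](O)[C@@H]1[C@@](C)(/C=C\C)CC[C@@]1(O)C(C)C | intermediate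
11 | (1R,4R,5S,6S)-dauca-8(14),9-diene-4,6-diol (4β-OH, 5α-H, 6α-OH, angular methyl β) | O[C@H]1CC(=C)C=C[C@@]2(C)CC[C@@](O)(C(C)C)[C@H]12 | intermediate
12 | (1R,4R,5S,6S,8R)-8,14-epoxydauc-9-ene-4,6-diol (epoxide oxygen α) | O[C@H]1C[C@]2(CO2)C=C[C@@]3(C)CC[C@@](O)(C(C)C)[C@H]13 | intermediate
13 | (1R,4R,5S,6S,8R)-8,14-epoxy-4-hydroxydauc-9-en-6-yl 3-methylbutanoate | CC(C)CC(=O)O[C@H]1C[C@]2(CO2)C=C[C@@]3(C)CC[C@@](O)(C(C)C)[C@H]13 | intermediate
14 | (1S,4R,5S,6S,8S,9S,10S)-8,14-epoxy-4,9,10-trihydroxydaucan-6-yl 3-methylbutanoate (CNP0307265.1) | CC(C)CC(=O)O[C@H]1C[C@]2(CO2)[C@@H](O)[C@@H](O)[C@@]2(C)CC[C@@](O)(C(C)C)[C@H]12 | target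

## Step count and risks

Total step count: 7. Longest linear sequence: 7 steps (from 1).

The three steps most likely to fail are steps 1, 3 and 4.

**Step 1 (the proposed new step).** The Z-alkenyl transfer may give low enantioselectivity, the aluminium enolate may not condense cleanly with the orthoformate, or the facial bias at C5 may be weaker than argued. The fallback uses known chemistry and sets out from 1. Hex-1-yne is hydroaluminated with i-Bu2AlH and the (E)-hexenyl alane is added to 1 under established copper-catalysed enantioselective conditions for alkenyl alanes and β-methyl cycloalkenones. The resulting aluminium enolate F1 is silylated in the flask with TMSOTf to the trimethylsilyl enol ether F2, which is isolated and treated with HC(OMe)3 and catalytic TMSOTf (Mukaiyama reaction). Without the Z-substituent little facial bias is expected, so the trans acetal ketone F3 is separated by chromatography from its cis epimer F4. F3 is then carried through the conditions of steps 2 to 4: the tertiary alcohol F5, the hydroxy aldehyde F6 (not isolated), the homopropargylic diol F7 and, under ethylene, the triene F8 (not isolated). F8 ring-closes with loss of hex-1-ene and comes back to the route at 11.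

**Step 3.** The β-hydroxy aldehyde 8 can dehydrate or undergo retro-aldol cleavage, and chelate control in the Barbier addition may be incomplete, giving 9 as a mixture at C6.

**Step 4.** The ene–yne cross-metathesis with ethylene may stall on the free homopropargylic alcohol, or the carbene may close onto the inner 1,1-disubstituted alkene to give a six-membered ring. The fallback brings the diene in preformed and sets out from 7. The aldehyde 8, released as in step 3, is isoprenylated with 2-(bromomethyl)buta-1,3-diene and In powder in THF–H2O (same chelate control) to give the triene diol 10, now isolated. Plain ring-closing metathesis (second-generation Grubbs catalyst, CH2Cl2, 40 °C, high dilution, no ethylene) comes back to the route at 11. No compound outside the list is made.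

Further compounds
F1 | step 1 | diisobutylaluminium (R)-3-[(E)-hex-1-en-1-yl]-3-methylcyclopent-1-en-1-olate | CCCC/C=C/[C@@]1(C)CCC(O[Al](CC(C)C)CC(C)C)=C1
F2 | step 1 | {[(R)-3-[(E)-hex-1-en-1-yl]-3-methylcyclopent-1-en-1-yl]oxy}trimethylsilane | CCCC/C=C/[C@@]1(C)CCC(O[Si](C)(C)C)=C1
F3 | step 1 | (2S,3R)-2-(dimethoxymethyl)-3-[(E)-hex-1-en-1-yl]-3-methylcyclopentan-1-one | COC(OC)[C@@H]1[C@@](C)(/C=C/CCCC)CCC1=O
F4 | step 1 | (2R,3R)-2-(dimethoxymethyl)-3-[(E)-hex-1-en-1-yl]-3-methylcyclopentan-1-one | COC(OC)[C@H]1[C@@](C)(/C=C/CCCC)CCC1=O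
F5 | step 1 | (1R,2R,3R)-2-(dimethoxymethyl)-3-[(E)-hex-1-en-1-yl]-3-methyl-1-(propan-2-yl)cyclopentan-1-ol | COC(OC)[C@@H]1[C@@](C)(/C=C/CCCC)CC[C@@]1(O)C(C)C
F6 | step 1 | (1R,2R,5R)-5-[(E)-hex-1-en-1-yl]-2-hydroxy-5-methyl-2-(propan-2-yl)cyclopentane-1-carbaldehyde | O=C[C@@H]1[C@@](C)(/C=C/CCCC)CC[C@@]1(O)C(C)C
F7 | step 1 | (1R,2S,3R)-3-[(E)-hex-1-en-1-yl]-2-[(1S)-1-hydroxybut-3-yn-1-yl]-3-methyl-1-(propan-2-yl)cyclopentan-1-ol | C#CC[C@H](O)[C@@H]1[C@@](C)(/C=C/CCCC)CC[C@@]1(O)C(C)C
F8 | step 1 | (1R,2S,3R)-3-[(E)-hex-1-en-1-yl]-2-[(1S)-1-hydroxy-3-methylidenepent-4-en-1-yl]-3-methyl-1-(propan-2-yl)cyclopentan-1-ol | C=CC(=C)C[C@H](O)[C@@H]1[C@@](C)(/C=C/CCCC)CC[C@@]1(O)C(C)C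
F0 | step 4 | none | none
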